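**Strategy.** The route rests on cutting the bond between ring C1 and the side-chain CH(CH3) carbon. These two vicinal stereocentres both sit allylic to the ring C2=C3 alkene and so form a γ,δ-unsaturated acid retron. An Ireland–Claisen rearrangement of an (S,E)-allylic propionate built from (R)-linalool makes this bond and both stereocentres in one operation and leaves a propenyl group on C1. Ring-closing metathesis with the linalool vinyl group then closes the cyclohexene, whose C4 carbinol (methyl, hydroxyl) is the untouched linalool stereocentre. Homologation, asymmetric alkynylation, trans-hydroalumination–iodination and Negishi coupling finish the enoate side chain.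

Key step: step 6

Assumption: the (R,R)-ProPhenol/Me2Zn catalyst is taken to deliver the alkynyl group to the Re face of aldehyde 19 (4S carbinol); should a test run show the opposite sense, the (S,S)-ligand is used and nothing else changes.

Step 1
Reactants: 1 (R)-(−)-linalool
Product: 2 (3R)-3,7-dimethyl-3-(triethylsilyloxy)octa-1,6-diene
Conditions: Et3SiOTf, 2,6-lutidine, CH2Cl2, −78 → 0 °C
Reagents that add atoms: triethylsilyl trifluoromethanesulfonate, CC[Si](CC)(CC)OS(=O)(=O)C(F)(F)F
Why: Silylation of a hindered tertiary alcohol with a silyl triflate and a hindered pyridine base should be clean, the ether prevents lactol formation and oxa-Michael addition in the next steps, and the stereocentre is not touched.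

Step 2
Reactants: 2 (3R)-3,7-dimethyl-3-(triethylsilyloxy)octa-1,6-diene
Product: 4 (4R)-4-methyl-4-(triethylsilyloxy)hex-5-enal, via secondary ozonide 3 (not isolated)
Conditions: O3 (about 1 equiv., Sudan Red 7B end-point), CH2Cl2, −78 °C; then PPh3, −78 °C → rt
Reagents that add atoms: ozone, [O-][O+]=O
Why: Chemoselective ozonolysis should work because electrophilic ozone adds much faster to the electron-rich trisubstituted alkene than to the monosubstituted vinyl group, which is deactivated by the allylic silyloxy group and shielded by the quaternary carbon; reductive work-up of the ozonide releases the aldehyde.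

Step 3
Reactants: 4 (4R)-4-methyl-4-(triethylsilyloxy)hex-5-enal; 5 1-(triphenylphosphoranylidene)propan-2-one
Product: 6 (3E,7R)-7-methyl-7-(triethylsilyloxy)nona-3,8-dien-2-one
Conditions: toluene, 80 °C
Reagents that add atoms: none
Why: Wittig olefination with a stabilised keto ylide should give the E enone through reversible, thermodynamically controlled oxaphosphetane formation, under neutral conditions that leave the silyl ether alone.

Step 4
Reactants: 6 (3E,7R)-7-methyl-7-(triethylsilyloxy)nona-3,8-dien-2-one
Product: 7 (2S,3E,7R)-7-methyl-7-(triethylsilyloxy)nona-3,8-dien-2-ol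
Conditions: (R)-2-methyl-CBS-oxazaborolidine (20 mol%), catecholborane, toluene, −78 °C
Reagents that add atoms: none
Why: Corey–Bakshi–Shibata reduction in which the ketone binds the oxazaborolidine boron with the alkenyl group as the large substituent, so hydride reaches the Re face and sets the 2S carbinol under catalyst control; catecholborane at low temperature should neither hydroborate the vinyl group nor reduce the enone in the 1,4-sense.

Step 5
Reactants: 7 (2S,3E,7R)-7-methyl-7-(triethylsilyloxy)nona-3,8-dien-2-ol; 8 propanoyl chloride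
Product: 9 (2S,3E,7R)-7-methyl-7-(triethylsilyloxy)nona-3,8-dien-2-yl propanoate
Conditions: Et3N, DMAP (cat.), CH2Cl2, 0 °C → rt
Reagents that add atoms: none
Why: DMAP-catalysed acylation of a secondary allylic alcohol at oxygen proceeds with retention at the carbinol and without allylic transposition.

Step 6
Reactants: 9 (2S,3E,7R)-7-methyl-7-(triethylsilyloxy)nona-3,8-dien-2-yl propanoate
Product: 12 (2S,3R,6R)-2,6-dimethyl-3-[(E)-prop-1-enyl]-6-(triethylsilyloxy)oct-7-enoic acid, via silyl ketene acetal 10 (not isolated), via trimethylsilyl ester 11 (not isolated)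
Conditions: LiN(iPr)2 (LDA), THF/DMPU, −78 °C; Me3SiCl, −78 °C → rt, then 50 °C; H2O/MeOH, citric acid to pH 4
Reagents that add atoms: none
Why: Deprotonation in the presence of DMPU gives the ester enolate with the α-methyl cis to the enolate oxygen, silylation fixes this geometry in 10, and on warming 10 undergoes a concerted suprafacial [3,3]-sigmatropic shift through a chair transition state in which the bond between the future ring C1 and the side-chain CH(CH3) carbon forms as the allylic C–O bond breaks. The closest known reaction type is the Ireland–Claisen rearrangement of E-configured secondary allylic propionates. No ring is closed here; the rearrangement only places a propenyl group on the future C1 for the six-membered ring closure of step 7. The stereocentre at the future ring C1 (3R in 12) is controlled by the 2S carbinol of 9, whose methyl group lies equatorial in the chair so that the new bond forms on one face of the E alkene (1,3-chirality transfer). The α-stereocentre (2S in 12) is controlled by the ketene acetal geometry, the methyl cis to the silyloxy group lying equatorial next to the equatorial chain of the E alkene, which gives the syn pair. The step thus needs facial selectivity and simple syn diastereoselectivity, secured by the single small-substituent S carbinol on an E-disubstituted alkene and by the DMPU-controlled enolate geometry, while the remote silyl ether and vinyl group stay inert and 11 is hydrolysed to 12 on work-up.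

Step 7
Reactants: 12 (2S,3R,6R)-2,6-dimethyl-3-[(E)-prop-1-enyl]-6-(triethylsilyloxy)oct-7-enoic acid
Product: 13 (2S)-2-[(1R,4R)-4-methyl-4-(triethylsilyloxy)cyclohex-2-en-1-yl]propanoic acid
Conditions: second-generation Grubbs catalyst RuCl2(=CHPh)(H2IMes)(PCy3) (5 mol%), CH2Cl2, high dilution, 40 °C
Reagents that add atoms: none
Why: Ring-closing metathesis of the 1,7-diene joins the propenyl and vinyl carbons into the ring C2=C3 alkene of an unstrained cyclohexene, driven by loss of propene; the catalyst tolerates the free acid and the silyl ether, and no stereocentre is affected.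

Step 8
Reactants: 13 (2S)-2-[(1R,4R)-4-methyl-4-(triethylsilyloxy)cyclohex-2-en-1-yl]propanoic acid
Product: 15 (3S)-1-diazo-3-[(1R,4R)-4-methyl-4-(triethylsilyloxy)cyclohex-2-en-1-yl]butan-2-one, via mixed anhydride 14 (not isolated)
Conditions: iBuOCOCl, Et3N, THF, −15 °C; then CH2N2 (excess, Et2O), 0 °C → rt
Reagents that add atoms: diazomethane, C=[N+]=[N-]
Why: This is the first half of an Arndt–Eistert homologation, in which diazomethane is acylated by the mixed carbonic anhydride at its more electrophilic acyl carbon; the cold, weakly basic activation should not epimerise the α-stereocentre.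

Step 9
Reactants: 15 (3S)-1-diazo-3-[(1R,4R)-4-methyl-4-(triethylsilyloxy)cyclohex-2-en-1-yl]butan-2-one
Product: 17 methyl (3R)-3-[(1S,4R)-4-methyl-4-(triethylsilyloxy)cyclohex-2-en-1-yl]butanoate, via ketene 16 (not isolated)
Conditions: PhCO2Ag (10 mol%), Et3N, MeOH, rt, dark
Reagents that add atoms: methanol, CO
Why: Silver-promoted Wolff rearrangement expels N2 while the stereogenic alkyl group migrates with retention to give ketene 16, which methanol traps as the one-carbon homologated ester.

Step 10
Reactants: 17 methyl (3R)-3-[(1S,4R)-4-methyl-4-(triethylsilyloxy)cyclohex-2-en-1-yl]butanoate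
Product: 19 (3R)-3-[(1S,4R)-4-methyl-4-(triethylsilyloxy)cyclohex-2-en-1-yl]butanal, via aluminium hemiacetal 18 (not isolated)
Conditions: iBu2AlH (1.1 equiv.), CH2Cl2, −78 °C; MeOH, then aq. potassium sodium tartrate (KNaC4H4O6)
Reagents that add atoms: none
Why: Partial ester reduction with iBu2AlH relies on the tetrahedral aluminium hemiacetal 18 persisting at −78 °C until the quench, so the aldehyde is released only on work-up; the β-stereocentre cannot epimerise.

Step 11
Reactants: 19 (3R)-3-[(1S,4R)-4-methyl-4-(triethylsilyloxy)cyclohex-2-en-1-yl]butanal; 20 methyl prop-2-ynoate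
Product: 22 methyl (4S,6R)-4-hydroxy-6-[(1S,4R)-4-methyl-4-(triethylsilyloxy)cyclohex-2-en-1-yl]hept-2-ynoate, via zinc acetylide 21 (not isolated)
Conditions: Me2Zn, (R,R)-ProPhenol (20 mol%), Ph3P=O (40 mol%), toluene, 0–4 °C; aq. NH4Cl
Reagents that add atoms: none
Why: In this catalytic asymmetric zinc alkynylation, Me2Zn converts the propiolate into acetylide 21, which is transferred inside the chiral dinuclear zinc–ProPhenol pocket to the Re face of the aldehyde, setting the 4S carbinol under catalyst control with little influence expected from the remote β-stereocentre.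

Step 12
Reactants: 22 methyl (4S,6R)-4-hydroxy-6-[(1S,4R)-4-methyl-4-(triethylsilyloxy)cyclohex-2-en-1-yl]hept-2-ynoate
Product: 24 methyl (2Z,4S,6R)-4-hydroxy-2-iodo-6-[(1S,4R)-4-methyl-4-(triethylsilyloxy)cyclohex-2-en-1-yl]hept-2-enoate, via cyclic alkenylaluminate 23 (not isolated)
Conditions: NaAlH2(OCH2CH2OMe)2, THF, −72 °C; then I2, −72 → −20 °C; aq. Na2S2O3, aq. potassium sodium tartrate (KNaC4H4O6)
Reagents that add atoms: iodine, [I][I]
Why: In this hydroxyl-directed trans-hydroalumination of a γ-hydroxy ynoate, the aluminate bound to the carbinol oxygen delivers hydride to the alkyne carbon next to the carbinol and places aluminium anti on the ester-bearing carbon (23); iodinolysis with retention then gives the Z iodide, and the low temperature spares the methyl ester.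

Step 13
Reactants: 25 5-bromo-2-methylpent-2-ene
Product: 26 (4-methylpent-3-en-1-yl)zinc bromide (THF solution, titrated and used directly)
Conditions: Zn dust (activated with BrCH2CH2Br and Me3SiCl), LiCl, THF, 50 °C
Reagents that add atoms: zinc, [Zn]
Why: Direct oxidative insertion of activated zinc into a primary alkyl bromide, accelerated by LiCl, gives the alkylzinc bromide; the trisubstituted alkene is inert.

Step 14
Reactants: 24 methyl (2Z,4S,6R)-4-hydroxy-2-iodo-6-[(1S,4R)-4-methyl-4-(triethylsilyloxy)cyclohex-2-en-1-yl]hept-2-enoate; 26 (4-methylpent-3-en-1-yl)zinc bromide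
Product: 27 methyl (2E,4S,6R)-4-hydroxy-6-[(1S,4R)-4-methyl-4-(triethylsilyloxy)cyclohex-2-en-1-yl]-2-(4-methylpent-3-en-1-yl)hept-2-enoate
Conditions: Pd(OAc)2 (3 mol%), SPhos (6 mol%), THF, 25 °C, slow addition of 26 (excess)
Reagents that add atoms: none
Why: In this Negishi coupling, zerovalent palladium inserts into the alkenyl carbon–iodine bond with retention, and the bulky biarylphosphine makes reductive elimination of the alkyl–alkenyl pair faster than β-hydride elimination; the weakly basic alkylzinc halide tolerates the free hydroxyl, and the alkene geometry is carried over unchanged.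

Step 15
Reactants: 27 methyl (2E,4S,6R)-4-hydroxy-6-[(1S,4R)-4-methyl-4-(triethylsilyloxy)cyclohex-2-en-1-yl]-2-(4-methylpent-3-en-1-yl)hept-2-enoate
Product: 28 methyl (2E,4S,6R)-4-acetoxy-6-[(1S,4R)-4-methyl-4-(triethylsilyloxy)cyclohex-2-en-1-yl]-2-(4-methylpent-3-en-1-yl)hept-2-enoate
Conditions: Ac2O, pyridine, DMAP (cat.), CH2Cl2, 0 °C → rt
Reagents that add atoms: acetic anhydride, CC(=O)OC(C)=O
Why: DMAP-catalysed acetylation of the secondary alcohol proceeds with retention at C4, and since the tertiary alcohol is still silylated only one acetate can form.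

Step 16
Reactants: 28 methyl (2E,4S,6R)-4-acetoxy-6-[(1S,4R)-4-methyl-4-(triethylsilyloxy)cyclohex-2-en-1-yl]-2-(4-methylpent-3-en-1-yl)hept-2-enoate
Product: 29 methyl (2E,4S,6R)-4-acetoxy-6-[(1S,4R)-4-hydroxy-4-methylcyclohex-2-en-1-yl]-2-(4-methylpent-3-en-1-yl)hept-2-enoate (CNP0360342.1)
Conditions: HF·pyridine, excess pyridine, THF, 0 °C → rt
Reagents that add atoms: none
Why: Fluoride cleaves the tertiary triethylsilyl ether through formation of the strong Si–F bond, and the pyridine buffer should leave the acetate, the enoate and the acid-sensitive tertiary allylic alcohol intact.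

**Compound list**

1 | (R)-(−)-linalool, (3R)-3,7-dimethylocta-1,6-dien-3-ol | C=C[C@](C)(O)CCC=C(C)C | starting material
2 | (3R)-3,7-dimethyl-3-(triethylsilyloxy)octa-1,6-diene | C=C[C@](C)(O[Si](CC)(CC)CC)CCC=C(C)C | intermediate
3 | secondary ozonide, 3,3-dimethyl-5-[(3R)-3-methyl-3-(triethylsilyloxy)pent-4-en-1-yl]-1,2,4-trioxolane (formed in the flask, epimers at ring C5) | C=C[C@](C)(O[Si](CC)(CC)CC)CCC1OOC(C)(C)O1 | intermediate
4 | (4R)-4-methyl-4-(triethylsilyloxy)hex-5-enal | C=C[C@](C)(O[Si](CC)(CC)CC)CCC=O | intermediate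
5 | 1-(triphenylphosphoranylidene)propan-2-one | CC(=O)C=P(c1ccccc1)(c1ccccc1)c1ccccc1 | starting material
6 | (3E,7R)-7-methyl-7-(triethylsilyloxy)nona-3,8-dien-2-one | C=C[C@](C)(O[Si](CC)(CC)CC)CC/C=C/C(C)=O | intermediate
7 | (2S,3E,7R)-7-methyl-7-(triethylsilyloxy)nona-3,8-dien-2-ol | C=C[C@](C)(O[Si](CC)(CC)CC)CC/C=C/[C@H](C)O | intermediate
8 | propanoyl chloride | CCC(=O)Cl | starting material
9 | (2S,3E,7R)-7-methyl-7-(triethylsilyloxy)nona-3,8-dien-2-yl propanoate | C=C[C@](C)(O[Si](CC)(CC)CC)CC/C=C/[C@H](C)OC(=O)CC | intermediate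
10 | trimethylsilyl ketene acetal of 9, methyl cis to the trimethylsilyloxy group (formed in the flask) | C=C[C@](C)(O[Si](CC)(CC)CC)CC/C=C/[C@H](C)O/C(=C/C)O[Si](C)(C)C | intermediate
11 | trimethylsilyl (2S,3R,6R)-2,6-dimethyl-3-[(E)-prop-1-enyl]-6-(triethylsilyloxy)oct-7-enoate (formed in the flask) | C=C[C@](C)(O[Si](CC)(CC)CC)CC[C@H](/C=C/C)[C@H](C)C(=O)O[Si](C)(C)C | intermediate
12 | (2S,3R,6R)-2,6-dimethyl-3-[(E)-prop-1-enyl]-6-(triethylsilyloxy)oct-7-enoic acid | C=C[C@](C)(O[Si](CC)(CC)CC)CC[C@H](/C=C/C)[C@H](C)C(=O)O | intermediate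
13 | (2S)-2-[(1R,4R)-4-methyl-4-(triethylsilyloxy)cyclohex-2-en-1-yl]propanoic acid | OC(=O)[C@@H](C)[C@H]1C=C[C@](C)(O[Si](CC)(CC)CC)CC1 | intermediate
14 | mixed isobutyl carbonic anhydride of 13 (formed in the flask) | CC(C)COC(=O)OC(=O)[C@@H](C)[C@H]1C=C[C@](C)(O[Si](CC)(CC)CC)CC1 | intermediate
15 | (3S)-1-diazo-3-[(1R,4R)-4-methyl-4-(triethylsilyloxy)cyclohex-2-en-1-yl]butan-2-one | [N-]=[N+]=CC(=O)[C@@H](C)[C@H]1C=C[C@](C)(O[Si](CC)(CC)CC)CC1 | intermediate
16 | alkylketene from 15, 3-[4-methyl-4-(triethylsilyloxy)cyclohex-2-en-1-yl]but-1-en-1-one with the stereocentres of 15 (formed in the flask) | O=C=C[C@@H](C)[C@H]1C=C[C@](C)(O[Si](CC)(CC)CC)CC1 | intermediate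
17 | methyl (3R)-3-[(1S,4R)-4-methyl-4-(triethylsilyloxy)cyclohex-2-en-1-yl]butanoate | COC(=O)C[C@@H](C)[C@H]1C=C[C@](C)(O[Si](CC)(CC)CC)CC1 | intermediate
18 | diisobutylaluminium hemiacetal of 17 (formed in the flask) | COC(O[Al](CC(C)C)CC(C)C)C[C@@H](C)[C@H]1C=C[C@](C)(O[Si](CC)(CC)CC)CC1 | intermediate
19 | (3R)-3-[(1S,4R)-4-methyl-4-(triethylsilyloxy)cyclohex-2-en-1-yl]butanal | O=CC[C@@H](C)[C@H]1C=C[C@](C)(O[Si](CC)(CC)CC)CC1 | intermediate
20 | methyl prop-2-ynoate (methyl propiolate) | C#CC(=O)OC | starting material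
21 | methylzinc acetylide of methyl propiolate (formed in the flask) | COC(=O)C#C[Zn]C | intermediate
22 | methyl (4S,6R)-4-hydroxy-6-[(1S,4R)-4-methyl-4-(triethylsilyloxy)cyclohex-2-en-1-yl]hept-2-ynoate | COC(=O)C#C[C@@H](O)C[C@@H](C)[C@H]1C=C[C@](C)(O[Si](CC)(CC)CC)CC1 | intermediate
23 | cyclic sodium alkenylaluminate, aluminium bound to the carbinol oxygen and to the ester-bearing alkene carbon (formed in the flask) | COC(=O)C1=C[C@H](C[C@@H](C)[C@H]2C=C[C@](C)(O[Si](CC)(CC)CC)CC2)O[Al-]1(OCCOC)OCCOC.[Na+] | intermediate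
24 | methyl (2Z,4S,6R)-4-hydroxy-2-iodo-6-[(1S,4R)-4-methyl-4-(triethylsilyloxy)cyclohex-2-en-1-yl]hept-2-enoate | COC(=O)/C(=C/[C@H](C[C@@H](C)[C@H]1C=C[C@](C)(O[Si](CC)(CC)CC)CC1)O)I | intermediate
25 | 5-bromo-2-methylpent-2-ene | CC(C)=CCCBr | starting material
26 | (4-methylpent-3-en-1-yl)zinc bromide | CC(C)=CCC[Zn]Br | intermediate
27 | methyl (2E,4S,6R)-4-hydroxy-6-[(1S,4R)-4-methyl-4-(triethylsilyloxy)cyclohex-2-en-1-yl]-2-(4-methylpent-3-en-1-yl)hept-2-enoate | COC(=O)/C(=C/[C@H](C[C@@H](C)[C@H]1C=C[C@](C)(O[Si](CC)(CC)CC)CC1)O)CCC=C(C)C | intermediate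
28 | methyl (2E,4S,6R)-4-acetoxy-6-[(1S,4R)-4-methyl-4-(triethylsilyloxy)cyclohex-2-en-1-yl]-2-(4-methylpent-3-en-1-yl)hept-2-enoate | COC(=O)/C(=C/[C@H](C[C@@H](C)[C@H]1C=C[C@](C)(O[Si](CC)(CC)CC)CC1)OC(C)=O)CCC=C(C)C | intermediate
29 | methyl (2E,4S,6R)-4-acetoxy-6-[(1S,4R)-4-hydroxy-4-methylcyclohex-2-en-1-yl]-2-(4-methylpent-3-en-1-yl)hept-2-enoate (CNP0360342.1) | COC(=O)/C(=C/[C@H](C[C@@H](C)[C@H]1C=C[C@](C)(O)CC1)OC(C)=O)CCC=C(C)C | target

**Step count and risks**

Total step count: 16. Longest linear sequence: 15 steps from (R)-linalool (steps 1–12 and 14–16); the organozinc reagent of step 13 is a one-step side branch.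

Steps most likely to fail:

Step 6. Incomplete control of the enolate geometry would let the anti diastereomer form and erode the syn relationship of the two new stereocentres. The fallback keeps the rearrangement but pairs the enolate geometry that forms dependably in THF alone (methyl trans to the silyloxy group) with a Z alkene and the opposite carbinol configuration; the two changes together lead to the same acid. It sets out from aldehyde 4. Ohira–Bestmann homologation (dimethyl (1-diazo-2-oxopropyl)phosphonate, K2CO3, MeOH) gives the terminal alkyne (3R)-3-methyl-3-(triethylsilyloxy)hept-1-en-6-yne F1. Lithiation with n-BuLi and acylation with N-methoxy-N-methylacetamide give the ynone (7R)-7-methyl-7-(triethylsilyloxy)non-8-en-3-yn-2-one F2. Noyori transfer hydrogenation with RuCl(p-cymene)[(R,R)-TsDPEN] in 2-propanol gives the propargylic alcohol (2R,7R)-7-methyl-7-(triethylsilyloxy)non-8-en-3-yn-2-ol F3. Semihydrogenation over Pd/CaCO3 poisoned with Pb(OAc)2 and quinoline gives the allylic alcohol (2R,3Z,7R)-7-methyl-7-(triethylsilyloxy)nona-3,8-dien-2-ol F4. Acylation with 8 gives (2R,3Z,7R)-7-methyl-7-(triethylsilyloxy)nona-3,8-dien-2-yl propanoate F5. LiN(iPr)2 in THF without DMPU followed by Me3SiCl gives the silyl ketene acetal with methyl trans to the trimethylsilyloxy group F6. F6 rearranges through the chair with the alkene substituent and the α-methyl both axial to silyl ester 11, and hydrolysis brings the route back at acid 12.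

Step 11. Poor facial selectivity, or aldol self-condensation of the enolisable aldehyde under the zinc conditions, would lower the stereochemical purity at C4. The fallback sets the carbinol by reagent-controlled ketone reduction instead. It sets out from aldehyde 19. Addition of the lithium acetylide of 20 (LiN(SiMe3)2, THF, −78 °C) gives the C4-epimeric mixture methyl (6R)-4-hydroxy-6-[(1S,4R)-4-methyl-4-(triethylsilyloxy)cyclohex-2-en-1-yl]hept-2-ynoate F7. Dess–Martin oxidation gives the γ-oxo ynoate methyl (6R)-6-[(1S,4R)-4-methyl-4-(triethylsilyloxy)cyclohex-2-en-1-yl]-4-oxohept-2-ynoate F8. Midland reduction with B-isopinocampheyl-9-borabicyclo[3.3.1]nonane prepared from (−)-α-pinene should deliver the 4S alcohol and return to the route at 22.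

Step 14. β-Hydride elimination at the alkylpalladium stage, or protonolysis of the organozinc by the free hydroxyl, could outrun the coupling and give reduced or uncoupled material. The fallback replaces the zinc partner by a boron partner. It sets out from iodide 24. Hydroboration of 4-methylpenta-1,3-diene at its terminal alkene with 9-borabicyclo[3.3.1]nonane gives 9-(4-methylpent-3-en-1-yl)-9-borabicyclo[3.3.1]nonane F9. B-alkyl Suzuki–Miyaura coupling of F9 with 24 (PdCl2(dppf), AsPh3, Cs2CO3, DMF/THF/H2O, rt) retains the alkene geometry and returns to the route at 27.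

Further compounds
F1 | step 6 | (3R)-3-methyl-3-(triethylsilyloxy)hept-1-en-6-yne | C=C[C@](C)(O[Si](CC)(CC)CC)CCC#C
F2 | step 6 | (7R)-7-methyl-7-(triethylsilyloxy)non-8-en-3-yn-2-one | C=C[C@](C)(O[Si](CC)(CC)CC)CCC#CC(C)=O
F3 | step 6 | (2R,7R)-7-methyl-7-(triethylsilyloxy)non-8-en-3-yn-2-ol | C=C[C@](C)(O[Si](CC)(CC)CC)CCC#C[C@@H](C)O
F4 | step 6 | (2R,3Z,7R)-7-methyl-7-(triethylsilyloxy)nona-3,8-dien-2-ol | C=C[C@](C)(O[Si](CC)(CC)CC)CC/C=C\[C@@H](C)O
F5 | step 6 | (2R,3Z,7R)-7-methyl-7-(triethylsilyloxy)nona-3,8-dien-2-yl propanoate | C=C[C@](C)(O[Si](CC)(CC)CC)CC/C=C\[C@@H](C)OC(=O)CC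
F6 | step 6 | trimethylsilyl ketene acetal of F5, methyl trans to the trimethylsilyloxy group | C=C[C@](C)(O[Si](CC)(CC)CC)CC/C=C\[C@@H](C)O/C(=C\C)O[Si](C)(C)C
F7 | step 11 | methyl (6R)-4-hydroxy-6-[(1S,4R)-4-methyl-4-(triethylsilyloxy)cyclohex-2-en-1-yl]hept-2-ynoate, C4 epimers | COC(=O)C#CC(O)C[C@@H](C)[C@H]1C=C[C@](C)(O[Si](CC)(CC)CC)CC1
F8 | step 11 | methyl (6R)-6-[(1S,4R)-4-methyl-4-(triethylsilyloxy)cyclohex-2-en-1-yl]-4-oxohept-2-ynoate | COC(=O)C#CC(=O)C[C@@H](C)[C@H]1C=C[C@](C)(O[Si](CC)(CC)CC)CC1
F9 | step 14 | 9-(4-methylpent-3-en-1-yl)-9-borabicyclo[3.3.1]nonane | CC(C)=CCCB1C2CCCC1CCC2
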